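Ring A is disconnected across C8–C8a, C6–C7 and C4a–C8a. Its three contiguous oxygens at C5, C6 and C7, of which only O7 is unmethylated, map onto the two enol-ether carbons of a squarate-derived 2,3-dimethoxycyclobutenone (C5 and C6; its CH2 becomes C4a, its carbonyl C8a) and onto a triisopropylsiloxyacetylene (C7 and C8). A single thermal benzannulation of these two partners therefore builds ring A as the C8a phenol with O7 already set apart as a silyl ether. The phenol is then acetylated at C4a, aroylated with a silyl-protected ring B acid chloride, cyclodehydrated to the flavone and desilylated.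

Key step: step 6

Remark: ring A positions are given in flavone numbering (C4a, C5–C8, C8a) also for the monocyclic precursors; compounds 2, 3 and 11 each carry one stereocentre, should form as racemates and lose it again, so the achiral target needs no stereocontrol.

Step 1
Reactants: 1 dimethyl squarate
Product: 2 4-hydroxy-2,3-dimethoxycyclobut-2-en-1-one (racemic)
Conditions: LiAlH(OtBu)3 (1.05 equiv), THF, −78 °C; sat. aq. NH4Cl, 0 °C
Reagents that add atoms: none
Why: The bulky hydride adds once to one of the two equivalent carbonyls of the squarate (1,2-reduction of a vinylogous ester) and the aluminium alkoxide formed resists a second addition at low temperature, the new C4 stereocentre arising racemic and being removed again in step 3.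

Step 2
Reactants: 2 4-hydroxy-2,3-dimethoxycyclobut-2-en-1-one
Product: 3 4-chloro-2,3-dimethoxycyclobut-2-en-1-one (racemic)
Conditions: SOCl2 (1.1 equiv), 2,6-lutidine (1.2 equiv), CH2Cl2, −20 → 0 °C
Reagents that add atoms: thionyl chloride, O=S(Cl)Cl
Why: Deoxychlorination via the chlorosulfite, in which the methoxy-stabilised cyclobutenyl cation is captured by chloride at C4 to restore the conjugated vinylogous ester, should give the racemic allylic α-chloro ketone under cold, buffered, water-free conditions.

Step 3
Reactants: 3 4-chloro-2,3-dimethoxycyclobut-2-en-1-one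
Product: 4 2,3-dimethoxycyclobut-2-en-1-one
Conditions: Zn dust, AcOH, TMEDA, MeOH, 0 °C → rt
Reagents that add atoms: none
Why: Zinc inserts into the activated C–Cl bond and the zinc enolate is protonated at C4 (reductive dehalogenation of an α-chloro ketone, as used for 4-chlorocyclobutenones), which removes the stereocentre, while methanol as solvent makes any alkoxy exchange at the vinylogous ester degenerate.

Step 4
Reactants: 5 trimethylsilylacetylene
Product: 8 triisopropyl{[(trimethylsilyl)ethynyl]oxy}silane, via lithium (trimethylsilyl)acetylide 6 (not isolated), via lithium (trimethylsilyl)ethynolate 7 (not isolated)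
Conditions: n-BuLi, THF, −78 °C; t-BuOOLi (from t-BuOOH and LiN(SiMe3)2), THF, −78 → 0 °C; iPr3SiOTf, −78 → 0 °C
Reagents that add atoms: tert-butyl hydroperoxide, CC(C)(C)OO; triisopropylsilyl trifluoromethanesulfonate, CC(C)[Si](C(C)C)(C(C)C)OS(=O)(=O)C(F)(F)F
Why: The lithium acetylide attacks the peroxide oxygen of t-BuOOLi with loss of tert-butoxide (oxidation of an acetylide to a lithium ynolate) and the hard, bulky silyl triflate then traps the ynolate on oxygen, giving a triisopropylsilyl ynol ether that is stable to isolation.

Step 5
Reactants: 8 triisopropyl{[(trimethylsilyl)ethynyl]oxy}silane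
Product: 9 ethynyloxy(triisopropyl)silane
Conditions: K2CO3 (cat.), MeOH, 0 °C, short reaction time; pentane extraction
Reagents that add atoms: none
Why: Carbonate-catalysed methanolysis cleaves the unhindered C(sp)–SiMe3 bond (protodesilylation of a silylalkyne) far faster than methoxide can reach the shielded silicon of the triisopropylsilyl ynol ether, which should survive a short reaction at 0 °C.

Step 6
Reactants: 4 2,3-dimethoxycyclobut-2-en-1-one; 9 ethynyloxy(triisopropyl)silane
Product: 14 3,4-dimethoxy-5-(triisopropylsilyloxy)phenol, via vinylketene 10 (not isolated), via vinylcyclobutenone 11 (not isolated), via dienylketene 12 (not isolated), via cyclohexadienone 13 (not isolated)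
Conditions: 9 (1.3 equiv), toluene, 110 °C, sealed tube, argon
Reagents that add atoms: none
Why: Proposed new method: heating opens 4 by four-electron electrocyclic cleavage of its C1–C4 bond to vinylketene 10, whose ketene C=C adds the electron-rich alkyne 9 in a [2+2] cycloaddition (C8–C8a and C6–C7) to give vinylcyclobutenone 11, which reopens to dienylketene 12 and closes ring A by a thermal disrotatory six-electron electrocyclisation (C4a–C8a) to cyclohexadienone 13, the keto tautomer of phenol 14. The closest known reaction is the Danheiser benzannulation of alkyl- and aryl-substituted cyclobutenones with triisopropylsiloxyalkynes, which gives resorcinol monosilyl ethers, and the thermal opening of squarate-derived 2,3-dialkoxycyclobutenones to dialkoxyvinylketenes is also established, so only the pairing of a C4-unsubstituted 2,3-dialkoxycyclobutenone with a siloxyalkyne is unproven. The six-membered ring A is the only ring that is kept, the four-membered ring of 11 being transient. No stereocentre remains in 14, since the quaternary centre of 11 forms racemic and is destroyed on ring opening. The step needs the regiochemistry of the [2+2] addition, which polarity secures: the unsubstituted, nucleophilic alkyne carbon attacks the electrophilic ketene carbonyl carbon, so the siloxy carbon bonds to the methoxy-bearing ketene carbon and ends next to the C6 methoxy carbon and meta to the new hydroxyl. It also needs the vinyl group of 11 to rotate inward on ring opening, which the outward preference of the geminal methoxy donor ensures, giving the Z-dienylketene that is able to cyclise.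

Step 7
Reactants: 14 3,4-dimethoxy-5-(triisopropylsilyloxy)phenol
Product: 15 1-[6-hydroxy-2,3-dimethoxy-4-(triisopropylsilyloxy)phenyl]ethan-1-one
Conditions: AcCl (1.2 equiv), TiCl4 (1.1 equiv), CH2Cl2, −20 °C → rt; cold 1 M HCl
Reagents that add atoms: acetyl chloride, CC(=O)Cl
Why: Lewis acid ortho-acylation of the titanium-bound phenol (Friedel–Crafts acylation, with Fries rearrangement of any O-acetate) should enter at C4a, which is ortho to the phenol oxygen and to the C5 methoxy group and para to the silyloxy group, because the other ortho carbon C8 is screened by the triisopropylsilyl ether, and chloride-based TiCl4 at low temperature leaves that ether and the methyl ethers intact.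

Step 8
Reactants: 16 3-hydroxy-4,5-dimethoxybenzoic acid
Product: 18 3,4-dimethoxy-5-(triisopropylsilyloxy)benzoic acid, via bis-silylated ester 17 (not isolated)
Conditions: iPr3SiCl (2.3 equiv), imidazole, DMF, 40 °C; then K2CO3, THF–MeOH–H2O, rt; 1 M HCl to pH 3, 0 °C
Reagents that add atoms: triisopropylsilyl chloride, CC(C)[Si](Cl)(C(C)C)C(C)C
Why: Silylation of both the phenol and the acid is followed by selective solvolysis of the far more labile silyl ester under mild carbonate conditions that the hindered aryl triisopropylsilyl ether survives (protecting-group chemistry of a hydroxybenzoic acid).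

Step 9
Reactants: 18 3,4-dimethoxy-5-(triisopropylsilyloxy)benzoic acid
Product: 19 3,4-dimethoxy-5-(triisopropylsilyloxy)benzoyl chloride
Conditions: (COCl)2 (1.3 equiv), DMF (cat.), CH2Cl2, 0 °C → rt; evaporation, used crude
Reagents that add atoms: oxalyl chloride, O=C(Cl)C(=O)Cl
Why: Vilsmeier-type activation by the chloroiminium salt from oxalyl chloride and DMF converts the acid into the acid chloride under conditions (anhydrous HCl) that aryl silyl ethers tolerate.

Step 10
Reactants: 15 1-[6-hydroxy-2,3-dimethoxy-4-(triisopropylsilyloxy)phenyl]ethan-1-one; 19 3,4-dimethoxy-5-(triisopropylsilyloxy)benzoyl chloride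
Product: 21 1-[3,4-dimethoxy-5-(triisopropylsilyloxy)phenyl]-3-[6-hydroxy-2,3-dimethoxy-4-(triisopropylsilyloxy)phenyl]propane-1,3-dione, via dilithium enolate–phenoxide 20 (not isolated)
Conditions: LiN(SiMe3)2 (3.2 equiv), THF, −78 → −10 °C; 19 (1.05 equiv), −78 °C → rt; aq. NH4Cl
Reagents that add atoms: none
Why: The phenoxide–enolate dianion is acylated at the enolate carbon by the aroyl chloride (one-flask variant of the Baker–Venkataraman synthesis of 1,3-diketones; any O-aroyl ester formed rearranges to the same diketone under the excess amide base), and the non-nucleophilic base leaves both aryl silyl ethers untouched.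

Step 11
Reactants: 21 1-[3,4-dimethoxy-5-(triisopropylsilyloxy)phenyl]-3-[6-hydroxy-2,3-dimethoxy-4-(triisopropylsilyloxy)phenyl]propane-1,3-dione
Product: 22 2-[3,4-dimethoxy-5-(triisopropylsilyloxy)phenyl]-5,6-dimethoxy-7-(triisopropylsilyloxy)-4H-chromen-4-one
Conditions: TsOH·H2O (cat.), toluene, 90 °C
Reagents that add atoms: none
Why: Acid-catalysed cyclodehydration, the phenolic hydroxyl at C8a adding to the ring B carbonyl to give a cyclic hemiketal that loses water to the aromatic 4-pyranone, closes ring C under conditions mild enough for aryl triisopropylsilyl ethers.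

Step 12
Reactants: 22 2-[3,4-dimethoxy-5-(triisopropylsilyloxy)phenyl]-5,6-dimethoxy-7-(triisopropylsilyloxy)-4H-chromen-4-one
Product: 23 7-hydroxy-2-(3-hydroxy-4,5-dimethoxyphenyl)-5,6-dimethoxy-4H-chromen-4-one (7,5'-dihydroxy-5,6,3',4'-tetramethoxyflavone)
Conditions: Bu4NF (2.4 equiv), AcOH (2.4 equiv), THF, 0 °C → rt
Reagents that add atoms: none
Why: Fluoride attacks silicon and releases both phenols (fluoride-mediated desilylation of aryl silyl ethers), acetic acid buffering the phenoxides, while the four methyl ethers and the chromone are inert.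

Compound list
1 | dimethyl squarate (3,4-dimethoxycyclobut-3-ene-1,2-dione) | COC1=C(OC)C(=O)C1=O | starting material
2 | 4-hydroxy-2,3-dimethoxycyclobut-2-en-1-one (racemic) | COC1=C(OC)C(=O)C1O | intermediate
3 | 4-chloro-2,3-dimethoxycyclobut-2-en-1-one (racemic) | COC1=C(OC)C(=O)C1Cl | intermediate
4 | 2,3-dimethoxycyclobut-2-en-1-one | COC1=C(OC)C(=O)C1 | intermediate
5 | trimethylsilylacetylene | C#C[Si](C)(C)C | starting material
6 | lithium (trimethylsilyl)acetylide | [Li+].[C-]#C[Si](C)(C)C | intermediate
7 | lithium (trimethylsilyl)ethynolate | [Li+].[O-]C#C[Si](C)(C)C | intermediate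
8 | triisopropyl{[(trimethylsilyl)ethynyl]oxy}silane | C[Si](C)(C)C#CO[Si](C(C)C)(C(C)C)C(C)C | intermediate
9 | ethynyloxy(triisopropyl)silane | C#CO[Si](C(C)C)(C(C)C)C(C)C | intermediate
10 | 2,3-dimethoxybuta-1,3-dien-1-one (vinylketene) | COC(=C)C(OC)=C=O | intermediate
11 | 4-methoxy-4-(1-methoxyethenyl)-3-(triisopropylsilyloxy)cyclobut-2-en-1-one (racemic) | COC(=C)C1(OC)C(=O)C=C1O[Si](C(C)C)(C(C)C)C(C)C | intermediate
12 | (3Z)-4,5-dimethoxy-3-(triisopropylsilyloxy)hexa-1,3,5-trien-1-one (dienylketene) | O=C=C/C(O[Si](C(C)C)(C(C)C)C(C)C)=C(OC)\C(OC)=C | intermediate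
13 | 4,5-dimethoxy-3-(triisopropylsilyloxy)cyclohexa-2,4-dien-1-one | COC1=C(OC)C(O[Si](C(C)C)(C(C)C)C(C)C)=CC(=O)C1 | intermediate
14 | 3,4-dimethoxy-5-(triisopropylsilyloxy)phenol | COc1cc(O)cc(O[Si](C(C)C)(C(C)C)C(C)C)c1OC | intermediate
15 | 1-[6-hydroxy-2,3-dimethoxy-4-(triisopropylsilyloxy)phenyl]ethan-1-one | CC(=O)c1c(O)cc(O[Si](C(C)C)(C(C)C)C(C)C)c(OC)c1OC | intermediate
16 | 3-hydroxy-4,5-dimethoxybenzoic acid | COc1cc(C(=O)O)cc(O)c1OC | starting material
17 | triisopropylsilyl 3,4-dimethoxy-5-(triisopropylsilyloxy)benzoate | COc1cc(C(=O)O[Si](C(C)C)(C(C)C)C(C)C)cc(O[Si](C(C)C)(C(C)C)C(C)C)c1OC | intermediate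
18 | 3,4-dimethoxy-5-(triisopropylsilyloxy)benzoic acid | COc1cc(C(=O)O)cc(O[Si](C(C)C)(C(C)C)C(C)C)c1OC | intermediate
19 | 3,4-dimethoxy-5-(triisopropylsilyloxy)benzoyl chloride | COc1cc(C(=O)Cl)cc(O[Si](C(C)C)(C(C)C)C(C)C)c1OC | intermediate
20 | dilithium enolate–phenoxide of ketone 15 | [Li+].[Li+].C=C([O-])c1c([O-])cc(O[Si](C(C)C)(C(C)C)C(C)C)c(OC)c1OC | intermediate
21 | 1-[3,4-dimethoxy-5-(triisopropylsilyloxy)phenyl]-3-[6-hydroxy-2,3-dimethoxy-4-(triisopropylsilyloxy)phenyl]propane-1,3-dione | COc1cc(C(=O)CC(=O)c2c(O)cc(O[Si](C(C)C)(C(C)C)C(C)C)c(OC)c2OC)cc(O[Si](C(C)C)(C(C)C)C(C)C)c1OC | intermediate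
22 | 2-[3,4-dimethoxy-5-(triisopropylsilyloxy)phenyl]-5,6-dimethoxy-7-(triisopropylsilyloxy)-4H-chromen-4-one | COc1cc(-c2cc(=O)c3c(OC)c(OC)c(O[Si](C(C)C)(C(C)C)C(C)C)cc3o2)cc(O[Si](C(C)C)(C(C)C)C(C)C)c1OC | intermediate
23 | 7-hydroxy-2-(3-hydroxy-4,5-dimethoxyphenyl)-5,6-dimethoxy-4H-chromen-4-one | COc1cc(-c2cc(=O)c3c(OC)c(OC)c(O)cc3o2)cc(O)c1OC | target

Total step count: 12. Longest linear sequence: 8 steps (steps 1, 2, 3, 6, 7, 10, 11 and 12).

Steps most likely to fail

Step 6 (bears the proposed new method). The push–pull stabilised cyclobutenone may open too slowly at temperatures that the siloxyalkyne tolerates. Isomerisation of the alkyne to a silylketene, or dimerisation of the vinylketene, could then outrun the cycloaddition. The fallback uses known chemistry only, sets out from acid 18 and comes back at phenol 14. Reduction of 18 with BH3·THF should give [3,4-dimethoxy-5-(triisopropylsilyloxy)phenyl]methanol F1. Oxidation with MnO2 in CH2Cl2 should give 3,4-dimethoxy-5-(triisopropylsilyloxy)benzaldehyde F2. Baeyer–Villiger oxidation with mCPBA (NaHCO3, CH2Cl2), in which the electron-rich aryl group migrates, should give 3,4-dimethoxy-5-(triisopropylsilyloxy)phenyl formate F3. Brief methanolysis of the formate (NaHCO3, MeOH, 0 °C) then releases 14 with the silyl ether in place.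

Step 7. Acylation may compete at C8, or the silyl ether may be lost under the Lewis acid, which would remove the steric bias between the two ortho carbons. The fallback sets out from 14 and comes back at 15, and replaces steric control by directed metalation. MOMCl and iPr2NEt in CH2Cl2 should give triisopropyl[3,4-dimethoxy-5-(methoxymethoxy)phenoxy]silane F4. Ortho-lithiation (n-BuLi, THF, 0 °C) can only take place at C4a, which is flanked by two coordinating oxygens, because the silyloxy group neither directs nor admits the base at C8. Quenching with N-methoxy-N-methylacetamide should give 1-[2,3-dimethoxy-6-(methoxymethoxy)-4-(triisopropylsilyloxy)phenyl]ethan-1-one F5. HCl in MeOH at room temperature then cleaves the acetal ortho to the carbonyl and gives 15.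

Step 2. The activated alcohol may ionise to the methoxy-stabilised cyclobutenyl cation, followed by chloride return at C2 or by loss of methyl chloride. The outcome would be allylic transposition or collapse to the cyclobutenedione. The fallback sets out from 2 and comes back at 4, and avoids a halide altogether. Acetylation (Ac2O, pyridine, DMAP cat., CH2Cl2, 0 °C) should give 2,3-dimethoxy-4-oxocyclobut-2-en-1-yl acetate F6 (racemic) without ionisation. Single-electron reductive cleavage of this α-acyloxy ketone with SmI2 in THF–MeOH at −78 °C should then give 4 directly.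

Further compounds
F1 | step 6 | [3,4-dimethoxy-5-(triisopropylsilyloxy)phenyl]methanol | COc1cc(CO)cc(O[Si](C(C)C)(C(C)C)C(C)C)c1OC
F2 | step 6 | 3,4-dimethoxy-5-(triisopropylsilyloxy)benzaldehyde | COc1cc(C=O)cc(O[Si](C(C)C)(C(C)C)C(C)C)c1OC
F3 | step 6 | 3,4-dimethoxy-5-(triisopropylsilyloxy)phenyl formate | COc1cc(OC=O)cc(O[Si](C(C)C)(C(C)C)C(C)C)c1OC
F4 | step 7 | triisopropyl[3,4-dimethoxy-5-(methoxymethoxy)phenoxy]silane | COCOc1cc(OC)c(OC)c(O[Si](C(C)C)(C(C)C)C(C)C)c1
F5 | step 7 | 1-[2,3-dimethoxy-6-(methoxymethoxy)-4-(triisopropylsilyloxy)phenyl]ethan-1-one | CC(=O)c1c(OCOC)cc(O[Si](C(C)C)(C(C)C)C(C)C)c(OC)c1OC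
F6 | step 2 | 2,3-dimethoxy-4-oxocyclobut-2-en-1-yl acetate (racemic) | CC(=O)OC1C(OC)=C(OC)C1=O
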